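The earlier runs and the new flask are calculated for substances that don't exist; scatter was added.

The gamma run cannot show what another charge of free catalyst does, because it used 0.1 mol%, the same as the flask. Its readings can still show whether the catalyst wears out on the way.

- gamma: left-handed substrate 0.10 M; right-handed substrate 0.10 M; reagent 1.8 equiv; free catalyst 0.1 mol%; run made earlier
- flask: left-handed substrate 0.10 M; reagent 1.20 equiv; free catalyst 0.1 mol%; right-handed substrate 0.10 M

gamma run (percent of the left-handed substrate and right-handed substrate together charged)

| time / s | left-handed product / % | left-handed substrate / % |
|---|---|---|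
| 10.0 | 17.8 | 32.0 |
| 20.0 | 28.0 | 21.7 |
| 40.0 | 36.1 | 13.8 |
| 80.0 | 40.2 | 9.7 |

(standard deviation of a reading: 0.5 percentage points)

- factor on the rate of making left-handed product when 50% of the left-handed substrate and right-handed substrate together are converted if free catalyst is charged twice over
- factor on the rate when 50% of the left-handed substrate and right-handed substrate together are converted if free catalyst is charged at 1 mol% instead

- free catalyst is single-handed; left-handed substrate and right-handed substrate are mirror images of each other, charged as a racemate, each of them at the stated concentration
- no earlier run changes the charge of free catalyst; that part of a forecast is a guess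

The first setting is the reagent, the limiting reagent here. The flask's charge covers 60.0% of both substrates, more than the 50% mark. My own reckoning lets both hands consume it alike and takes a step first order in [left-handed substrate], [reagent] and live catalyst. The clock g = ln([left-handed substrate]/([left-handed substrate] − d)) then climbs in proportion to d and to live catalyst, where d is the excess of left-handed substrate over its share of reagent: 5.00% in gamma, 20.0% in the flask.

In gamma, g climbs at 0.00940 s⁻¹ from 20.0 s to 40.0 s, but slower afterwards, at 0.00687 s⁻¹. Read as catalyst loss, that is 0.628 min⁻¹, a rough reading, since the last point stands 4.7 percentage points above d with scatter 0.5 points. Carried to the flask's larger d, the clock reaches the mark in 0.356 min.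

The second setting is the catalyst. Loss rate over conversion rate, with time cancelled, gives the wear W, the catalyst lost per trip to the mark: 0.223. An n-fold charge runs the clock n times faster, wears W/n, and meets the same composition, so the factor is n·exp(W − W/n): 2.24 for the doubled charge, 12.2 at 1 mol%.

The forecast, reasoning that “a simple catalytic turnover gives order one”, gave 2 and 9, lower than my reckoning.

The flask gives 2.19 and 12.0.

    reagent + catalyst intermediate A → free catalyst + left-handed product (k = 1870 M⁻¹ s⁻¹)
    free catalyst + left-handed substrate ⇌ catalyst intermediate A (K = 16.8 M⁻¹, k = 2640 M⁻¹ s⁻¹)
    free catalyst + right-handed substrate ⇌ catalyst intermediate B (K = 52.1 M⁻¹, k = 6100 M⁻¹ s⁻¹)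
    reagent + free catalyst → spent catalyst A (k = 0.0892 M⁻¹ s⁻¹)
    free catalyst → spent catalyst B (k = 0.0235 s⁻¹)
    reagent + catalyst intermediate B → free catalyst + right-handed product (k = 793 M⁻¹ s⁻¹)

In the flask, by 0.600 min the loss of free catalyst and left-handed substrate to catalyst intermediate A has 91% of its turnover up to 6.00 min behind it, while spent catalyst B holds 19.1% of the catalyst and reaches 88.0% by 6.00 min. Read back through n·exp(W − W/n), the flask's 12.0 at 1 mol% corresponds to a wear of 0.206, where gamma's readings gave 0.223.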